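## Retrosynthetic overview
1. The target comes from its 3‑O‑TBS ether. The ten‑membered carbocycle is opened at C1=C2 by ring‑closing metathesis of a seco‑diene, so this ring is closed last.
2. The seco‑diene comes from esterifying 8‑OH with tiglic acid. Its cis α‑methylene‑γ‑butyrolactone comes from a zinc Barbier coupling/lactonisation that forms C6–C7 between an East allyl bromide and a West Z‑enal.
3. The East bromide comes from a Baylis–Hillman reaction and SN2′ bromination of an α‑silyloxy aldehyde. That aldehyde comes from L‑proline α‑aminoxylation (C8) after ozonolysis of (R)‑linalool (C10).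
4. The West enal comes from formylation of a Z‑alkenyl iodide. The iodide comes from lipase resolution (C3), vinyl addition, and anti‑carbomagnesiation/iodination of propargyl alcohol (Z‑C4=C5).
5. Ring order: γ‑lactone first (step 16), ten‑membered ring second (step 19).

Assumption: late intermediates carry the germacrane numbering of the target (C1=C2, C3‑OH, C4=C5, C6‑O‑lactone, C7, C8‑O‑tiglate, C9, C10‑OH, C11=C13, C12=O), and commercial (R)‑(–)‑linalool is taken as ≥95 % ee.

## East branch

Step 1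
Reactants: 1 (R)-(–)-linalool
Product: 2 (3R)-3,7-dimethyl-3-(triethylsilyloxy)octa-1,6-diene
Conditions: TESOTf, 2,6-lutidine, CH2Cl2, 0 °C
Reagents that add atoms: triethylsilyl triflate, CC[Si](CC)(CC)OS(=O)(=O)C(F)(F)F
Why: Silyl triflate silylation masks the hindered tertiary O10 so the later γ‑hydroxy aldehyde cannot close to a lactol; C10 (R) comes from the chiral pool and is never touched.

Step 2
Reactants: 2 (3R)-3,7-dimethyl-3-(triethylsilyloxy)octa-1,6-diene
Product: 4 (4R)-4-methyl-4-(triethylsilyloxy)hex-5-enal, via secondary ozonide 3 (not isolated)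
Conditions: O3 (1 equiv, Sudan III end point), CH2Cl2, –78 °C; Me2S, –78 °C → rt
Reagents that add atoms: ozone, [O-][O+]=O
Why: Chemoselective ozonolysis works because the electron‑rich trisubstituted alkene reacts far faster than the vinyl group next to quaternary C10, and reductive work‑up gives the C7 aldehyde.

Step 3
Reactants: 4 (4R)-4-methyl-4-(triethylsilyloxy)hex-5-enal
Product: 6 (2R,4R)-2-(anilinooxy)-4-methyl-4-(triethylsilyloxy)hex-5-en-1-ol, via α-aminoxy aldehyde 5 (not isolated)
Conditions: PhNO, L-proline (20 mol %), DMSO, rt, 30 min; then MeOH, NaBH4, 0 °C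
Reagents that add atoms: nitrosobenzene, O=Nc1ccccc1
Why: In this proline‑catalysed enamine α‑aminoxylation the acid‑directed attack on the L‑proline enamine sets C8 as R under catalyst control (dr >95:5), and immediate borohydride reduction prevents epimerisation.

Step 4
Reactants: 6 (2R,4R)-2-(anilinooxy)-4-methyl-4-(triethylsilyloxy)hex-5-en-1-ol
Product: 7 (2R,4R)-4-methyl-4-(triethylsilyloxy)hex-5-ene-1,2-diol
Conditions: Zn dust, AcOH–EtOH (1:4), rt, 1 h
Reagents that add atoms: none
Why: Dissolving‑metal N–O cleavage frees the 1,2‑diol without touching the alkene, the tertiary TES ether or the stereocentres.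

Step 5
Reactants: 7 (2R,4R)-4-methyl-4-(triethylsilyloxy)hex-5-ene-1,2-diol
Product: 8 (2R,4R)-4-methyl-1,2,4-tris(triethylsilyloxy)hex-5-ene
Conditions: TESCl (2.5 equiv), imidazole, CH2Cl2, 0 °C → rt
Reagents that add atoms: chlorotriethylsilane, CC[Si](CC)(CC)Cl
Why: Standard imidazole‑promoted silylation of both free hydroxyls prepares the selective oxidation of the next step.

Step 6
Reactants: 8 (2R,4R)-4-methyl-1,2,4-tris(triethylsilyloxy)hex-5-ene
Product: 10 (2R,4R)-4-methyl-2,4-bis(triethylsilyloxy)hex-5-enal, via alkoxysulfonium chloride 9 (not isolated)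
Conditions: (COCl)2 (4 equiv), DMSO (8 equiv), CH2Cl2, –78 → –35 °C, 30 min; Et3N, –78 → 0 °C
Reagents that add atoms: none
Why: In a Swern oxidation run directly on the silyl ether, only the unhindered primary O–SiEt3 is attacked by activated DMSO, so the α‑silyloxy aldehyde forms without a separate deprotection and without epimerisation at low temperature.

Step 7
Reactants: 10 (2R,4R)-4-methyl-2,4-bis(triethylsilyloxy)hex-5-enal; 11 methyl acrylate
Product: 12 methyl (4R,6R)-3-hydroxy-6-methyl-2-methylidene-4,6-bis(triethylsilyloxy)oct-7-enoate (C3 epimers)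
Conditions: 11 (5 equiv, neat), 3-hydroxyquinuclidine (0.5 equiv), rt, 3 d
Reagents that add atoms: none
Why: The Morita–Baylis–Hillman reaction suits this inductively activated α‑alkoxy aldehyde, and the new carbinol centre is irrelevant because it is erased in step 8.

Step 8
Reactants: 12 methyl (4R,6R)-3-hydroxy-6-methyl-2-methylidene-4,6-bis(triethylsilyloxy)oct-7-enoate
Product: 13 methyl (2Z,4R,6R)-2-(bromomethyl)-6-methyl-4,6-bis(triethylsilyloxy)octa-2,7-dienoate
Conditions: NBS, Me2S, CH2Cl2, 0 °C → rt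
Reagents that add atoms: N-bromosuccinimide, O=C1CCC(=O)N1Br
Why: Corey–Kim‑type activation followed by SN2′ attack of bromide converges both epimers on the Z‑bromide (minimised A1,3 strain) under near‑neutral conditions that spare the TES ethers.

## West branch

Step 9
Reactants: 14 propargyl alcohol
Product: 16 (Z)-3-iodo-2-methylprop-2-en-1-ol, via alkenylmagnesium alkoxide 15 (not isolated)
Conditions: MeMgBr (2.5 equiv), CuI (10 mol %), THF, –10 °C → rt; I2, THF, 0 °C
Reagents that add atoms: methylmagnesium bromide, C[Mg]Br; iodine, II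
Why: Copper‑catalysed, alkoxide‑directed anti‑carbomagnesiation gives the chelated alkenylmagnesium, and iodinolysis with retention fixes the Z geometry of C4=C5.

Step 10
Reactants: 16 (Z)-3-iodo-2-methylprop-2-en-1-ol
Product: 17 (Z)-3-iodo-2-methylprop-2-enal
Conditions: MnO2 (15 equiv), CH2Cl2, rt, dark, used at once
Reagents that add atoms: none
Why: Neutral heterogeneous allylic oxidation gives the enal without Z→E isomerisation when light and storage are avoided.

Step 11
Reactants: 17 (Z)-3-iodo-2-methylprop-2-enal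
Product: 18 (±)-(1Z)-1-iodo-2-methylpenta-1,4-dien-3-ol
Conditions: CH2=CHMgBr, THF, –78 °C
Reagents that add atoms: vinylmagnesium bromide, C=C[Mg]Br
Why: Grignard 1,2‑addition to the enal is much faster at –78 °C than iodine–magnesium exchange and installs C2 together with the racemic C3 carbinol.

Step 12
Reactants: 18 (±)-(1Z)-1-iodo-2-methylpenta-1,4-dien-3-ol
Product: 19 (1Z,3R)-1-iodo-2-methylpenta-1,4-dien-3-yl acetate
Conditions: Novozym 435 (CAL-B), vinyl acetate, MTBE–hexane, 30 °C, to 50 % conversion; chromatography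
Reagents that add atoms: vinyl acetate, C=COC(C)=O
Why: In this lipase kinetic resolution the Kazlauskas rule (large = branched iodoalkenyl, medium = vinyl) predicts fast acylation of the R alcohol, which sets C3.

Step 13
Reactants: 19 (1Z,3R)-1-iodo-2-methylpenta-1,4-dien-3-yl acetate
Product: 20 (1Z,3R)-1-iodo-2-methylpenta-1,4-dien-3-ol
Conditions: K2CO3 (0.2 equiv), MeOH, 0 °C → rt
Reagents that add atoms: none
Why: Base‑catalysed transesterification cleaves the acyl–O bond, so C3 keeps its configuration.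

Step 14
Reactants: 20 (1Z,3R)-1-iodo-2-methylpenta-1,4-dien-3-ol
Product: 21 tert-butyl{[(1Z,3R)-1-iodo-2-methylpenta-1,4-dien-3-yl]oxy}dimethylsilane
Conditions: TBSCl, imidazole, DMF, rt
Reagents that add atoms: tert-butyldimethylsilyl chloride, CC(C)(C)[Si](C)(C)Cl
Why: Silylation gives an O3 group that outlasts the TES ethers and keeps the secondary carbinol from degrading the metathesis catalyst later.

Step 15
Reactants: 21 tert-butyl{[(1Z,3R)-1-iodo-2-methylpenta-1,4-dien-3-yl]oxy}dimethylsilane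
Product: 24 (2Z,4R)-4-(tert-butyldimethylsilyloxy)-3-methylhexa-2,5-dienal, via alkenyllithium 22 (not isolated), via lithium hemiaminal alkoxide 23 (not isolated)
Conditions: t-BuLi (2.05 equiv), Et2O, –78 °C, 20 min; DMF, –78 → –20 °C; aq NH4Cl
Reagents that add atoms: N,N-dimethylformamide, CN(C)C=O
Why: Iodine–lithium exchange with retention followed by Bouveault formylation adds C6; in Et2O at –78 °C the alkenyllithium is configurationally stable and O→C silyl migration is slow.

## Union and endgame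

Step 16
Reactants: 13 methyl (2Z,4R,6R)-2-(bromomethyl)-6-methyl-4,6-bis(triethylsilyloxy)octa-2,7-dienoate; 24 (2Z,4R)-4-(tert-butyldimethylsilyloxy)-3-methylhexa-2,5-dienal
Product: 27 (4S,5S)-5-[(1Z,3R)-3-(tert-butyldimethylsilyloxy)-2-methylpenta-1,4-dien-1-yl]-4-[(1R,3R)-3-methyl-1,3-bis(triethylsilyloxy)pent-4-en-1-yl]-3-methylideneoxolan-2-one, via allylzinc bromide 25 (not isolated), via hydroxy ester 26 (not isolated)
Conditions: activated Zn dust, THF–sat. aq NH4Cl (4:1), 0 °C → rt; crude 26: PPTS (20 mol %), toluene, 45 °C; chromatography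
Reagents that add atoms: none
Why: In this zinc Barbier (Dreiding–Schmidt) 2‑(alkoxycarbonyl)allylation the allylzinc reacts at C7 (SE2′) through a chair with C8 cis to CH2Zn, giving the 6,7‑syn adduct and hence the cis lactone, while H8 sits in the alkene plane (A1,3 strain) so the aldehyde approaches anti to the C9 chain, giving target C6 (S) and C7 geometry (C7 reads S here only because O–Si raises the CIP rank of C8).

Step 17
Reactants: 27 bis-TES lactone
Product: 28 (4R,5S)-5-[(1Z,3R)-3-(tert-butyldimethylsilyloxy)-2-methylpenta-1,4-dien-1-yl]-4-[(1R,3R)-1,3-dihydroxy-3-methylpent-4-en-1-yl]-3-methylideneoxolan-2-one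
Conditions: PPTS (30 mol %), MeOH–CH2Cl2 (1:1), rt, monitored
Reagents that add atoms: none
Why: Acid‑catalysed methanolysis removes TES some hundredfold faster than TBS, which frees O8 and O10, while translactonisation to O8 would need a strained bicyclic orthoester.

Step 18
Reactants: 28 diol lactone; 29 tiglic acid
Product: 31 (1R,3R)-1-{(2S,3R)-2-[(1Z,3R)-3-(tert-butyldimethylsilyloxy)-2-methylpenta-1,4-dien-1-yl]-4-methylidene-5-oxooxolan-3-yl}-3-hydroxy-3-methylpent-4-en-1-yl (E)-2-methylbut-2-enoate, via mixed anhydride 30 (not isolated)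
Conditions: 29, 2,4,6-Cl3C6H2COCl, Et3N, toluene, rt; then 28, DMAP, rt → 40 °C
Reagents that add atoms: none
Why: Yamaguchi esterification acylates the secondary 8‑OH only, because the tertiary 10‑OH is inert; C8 is retained and the stable E acid cannot isomerise.

Step 19
Reactants: 31 seco-diene tiglate
Product: 32 (3aR,4R,6R,7Z,9R,10Z,11aS)-9-(tert-butyldimethylsilyloxy)-6-hydroxy-6,10-dimethyl-3-methylidene-2-oxo-2,3,3a,4,5,6,9,11a-octahydrocyclodeca[b]furan-4-yl (E)-2-methylbut-2-enoate
Conditions: Grubbs I, (PCy3)2Cl2Ru=CHPh (2 × 10 mol %), CH2Cl2 (0.5 mM), 40 °C, Ar sparge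
Reagents that add atoms: none
Why: In this ring‑closing metathesis the first‑generation catalyst sees only the two vinyl groups (α‑methylene lactone, tiglate and C4=C5 are spectators), the free tertiary allylic OH speeds carbene exchange at C1, the Z‑C4=C5 bond and cis lactone pre‑fold the chain, and ring strain is expected to favour the Z‑C1=C2 olefin.

Step 20
Reactants: 32 macrocyclic TBS ether
Product: 33 target, (3aR,4R,6R,7Z,9R,10Z,11aS)-6,9-dihydroxy-6,10-dimethyl-3-methylidene-2-oxo-2,3,3a,4,5,6,9,11a-octahydrocyclodeca[b]furan-4-yl (E)-2-methylbut-2-enoate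
Conditions: HF·pyridine, pyridine, THF, 0 °C → rt
Reagents that add atoms: none
Why: Buffered fluoride desilylation frees 3‑OH without harming the α‑methylene lactone, the tiglate or the bis‑allylic carbinol.

## Compound list
1 | (R)-(–)-linalool | C=C[C@](C)(O)CCC=C(C)C | starting material
2 | (3R)-3,7-dimethyl-3-(triethylsilyloxy)octa-1,6-diene | C=C[C@](C)(O[Si](CC)(CC)CC)CCC=C(C)C | intermediate
3 | secondary ozonide of 2 (epimers at the acetal CH) | C=C[C@](C)(O[Si](CC)(CC)CC)CCC1OOC(C)(C)O1 | intermediate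
4 | (4R)-4-methyl-4-(triethylsilyloxy)hex-5-enal | C=C[C@](C)(O[Si](CC)(CC)CC)CCC=O | intermediate
5 | (2R,4R)-2-(anilinooxy)-4-methyl-4-(triethylsilyloxy)hex-5-enal | C=C[C@](C)(O[Si](CC)(CC)CC)C[C@@H](ONc1ccccc1)C=O | intermediate
6 | (2R,4R)-2-(anilinooxy)-4-methyl-4-(triethylsilyloxy)hex-5-en-1-ol | C=C[C@](C)(O[Si](CC)(CC)CC)C[C@@H](ONc1ccccc1)CO | intermediate
7 | (2R,4R)-4-methyl-4-(triethylsilyloxy)hex-5-ene-1,2-diol | C=C[C@](C)(O[Si](CC)(CC)CC)C[C@@H](O)CO | intermediate
8 | (2R,4R)-4-methyl-1,2,4-tris(triethylsilyloxy)hex-5-ene | C=C[C@](C)(O[Si](CC)(CC)CC)C[C@@H](O[Si](CC)(CC)CC)CO[Si](CC)(CC)CC | intermediate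
9 | dimethyl{[(2R,4R)-4-methyl-2,4-bis(triethylsilyloxy)hex-5-en-1-yl]oxy}sulfonium chloride | C=C[C@](C)(O[Si](CC)(CC)CC)C[C@@H](O[Si](CC)(CC)CC)CO[S+](C)C.[Cl-] | intermediate
10 | (2R,4R)-4-methyl-2,4-bis(triethylsilyloxy)hex-5-enal | C=C[C@](C)(O[Si](CC)(CC)CC)C[C@@H](O[Si](CC)(CC)CC)C=O | intermediate
11 | methyl acrylate | C=CC(=O)OC | starting material
12 | methyl (4R,6R)-3-hydroxy-6-methyl-2-methylidene-4,6-bis(triethylsilyloxy)oct-7-enoate (C3 epimers) | C=C[C@](C)(O[Si](CC)(CC)CC)C[C@@H](O[Si](CC)(CC)CC)C(O)C(=C)C(=O)OC | intermediate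
13 | methyl (2Z,4R,6R)-2-(bromomethyl)-6-methyl-4,6-bis(triethylsilyloxy)octa-2,7-dienoate | C=C[C@](C)(O[Si](CC)(CC)CC)C[C@@H](O[Si](CC)(CC)CC)/C=C(\CBr)C(=O)OC | intermediate
14 | propargyl alcohol | C#CCO | starting material
15 | (Z)-3-(bromomagnesio)-2-methylprop-2-en-1-olate, bromomagnesium salt | Br[Mg]/C=C(/C)CO[Mg]Br | intermediate
16 | (Z)-3-iodo-2-methylprop-2-en-1-ol | I/C=C(/C)CO | intermediate
17 | (Z)-3-iodo-2-methylprop-2-enal | I/C=C(/C)C=O | intermediate
18 | (±)-(1Z)-1-iodo-2-methylpenta-1,4-dien-3-ol | I/C=C(/C)C(O)C=C | intermediate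
19 | (1Z,3R)-1-iodo-2-methylpenta-1,4-dien-3-yl acetate | I/C=C(/C)[C@H](OC(C)=O)C=C | intermediate
20 | (1Z,3R)-1-iodo-2-methylpenta-1,4-dien-3-ol | I/C=C(/C)[C@H](O)C=C | intermediate
21 | tert-butyl{[(1Z,3R)-1-iodo-2-methylpenta-1,4-dien-3-yl]oxy}dimethylsilane | I/C=C(/C)[C@H](O[Si](C)(C)C(C)(C)C)C=C | intermediate
22 | (1Z,3R)-3-(tert-butyldimethylsilyloxy)-2-methylpenta-1,4-dien-1-yllithium | [Li]/C=C(/C)[C@H](O[Si](C)(C)C(C)(C)C)C=C | intermediate
23 | lithium hemiaminal alkoxide from 22 and DMF | [Li]OC(N(C)C)/C=C(/C)[C@H](O[Si](C)(C)C(C)(C)C)C=C | intermediate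
24 | (2Z,4R)-4-(tert-butyldimethylsilyloxy)-3-methylhexa-2,5-dienal | O=C/C=C(/C)[C@H](O[Si](C)(C)C(C)(C)C)C=C | intermediate
25 | [(2Z,4R,6R)-2-(methoxycarbonyl)-6-methyl-4,6-bis(triethylsilyloxy)octa-2,7-dien-1-yl]zinc bromide | C=C[C@](C)(O[Si](CC)(CC)CC)C[C@@H](O[Si](CC)(CC)CC)/C=C(\C[Zn]Br)C(=O)OC | intermediate
26 | methyl (3S,4R,6R)-3-[(1S,2Z,4R)-4-(tert-butyldimethylsilyloxy)-1-hydroxy-3-methylhexa-2,5-dien-1-yl]-6-methyl-2-methylidene-4,6-bis(triethylsilyloxy)oct-7-enoate | C=C(C(=O)OC)[C@@H]([C@@H](O)/C=C(/C)[C@H](O[Si](C)(C)C(C)(C)C)C=C)[C@H](O[Si](CC)(CC)CC)C[C@@](C)(O[Si](CC)(CC)CC)C=C | intermediate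
27 | bis-TES cis-lactone (3R,6S,7S,8R,10R) | C=C1C(=O)O[C@@H](/C=C(/C)[C@H](O[Si](C)(C)C(C)(C)C)C=C)[C@H]1[C@H](O[Si](CC)(CC)CC)C[C@@](C)(O[Si](CC)(CC)CC)C=C | intermediate
28 | 8,10-diol cis-lactone (3R,6S,7R,8R,10R) | C=C1C(=O)O[C@@H](/C=C(/C)[C@H](O[Si](C)(C)C(C)(C)C)C=C)[C@H]1[C@H](O)C[C@@](C)(O)C=C | intermediate
29 | tiglic acid, (E)-2-methylbut-2-enoic acid | C/C=C(\C)C(=O)O | starting material
30 | tiglic 2,4,6-trichlorobenzoic anhydride | C/C=C(\C)C(=O)OC(=O)c1c(Cl)cc(Cl)cc1Cl | intermediate
31 | seco-diene 8-O-tiglate with 3-OTBS and free 10-OH (3R,6S,7R,8R,10R) | C=C1C(=O)O[C@@H](/C=C(/C)[C@H](O[Si](C)(C)C(C)(C)C)C=C)[C@H]1[C@H](OC(=O)/C(C)=C/C)C[C@@](C)(O)C=C | intermediate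
32 | 3-O-TBS ether of the target (1Z,4Z) | C=C1C(=O)O[C@H]2/C=C(/C)[C@H](O[Si](C)(C)C(C)(C)C)/C=C\[C@](C)(O)C[C@@H](OC(=O)/C(C)=C/C)[C@@H]12 | intermediate
33 | CNP0262559.2 | C=C1C(=O)O[C@H]2/C=C(/C)[C@H](O)/C=C\[C@](C)(O)C[C@@H](OC(=O)/C(C)=C/C)[C@@H]12 | target

## Counts and risks
Total step count: 20. Longest linear sequence: 13 steps (1 → 33 through steps 1–8 and 16–20). The West branch (steps 9–15) adds 7 steps.

**Step 16, Barbier coupling.**
- The face selectivity rests on an acyclic A1,3 model.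
- The fluxional allylzinc can leak to the anti adduct.
- It could also lose TESO– by vinylogous β‑elimination.

The fallback sets out from 12. Acetylation (Ac2O, DMAP) gives the Baylis–Hillman acetate F1. Copper‑catalysed SN2′ borylation (B2pin2, CuCl, KOAc, DMF) then gives the geometrically defined allylboronate F2. This reagent adds to 24 in toluene without any metal salt, through a rigid Zimmerman–Traxler chair (type I allylboration). Olefin geometry is therefore translated stereospecifically into the 6,7‑syn relation, and no carbanionic species exists that could eliminate. The sequence comes back to the route at 26, which is lactonised to 27 as before.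

**Step 19, ring‑closing metathesis.**
- The strained ten‑membered ring may close slowly, which would favour oligomers.
- It may give some E olefin.
- A more active catalyst would attack the α‑methylene group, giving six‑ or seven‑membered by‑products.

The fallback sets out from 31. HF·pyridine gives the seco‑diene diol F3. Slow addition of iPr2Si(OTf)2 with 2,6‑lutidine at high dilution ties O3 and O10 together as the cyclic silaketal F4. This is sterically possible because C4 and C9 lie on the same face of the new ring. Metathesis with Grubbs II is then a seven‑membered dioxasilepine closure between two neighbouring vinyl groups. That closure is fast, can only give the Z olefin, and leads to the bridged macrocycle F5. HF·pyridine removes the silicon bridge, and the sequence comes back at 33.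

**Step 7, Baylis–Hillman reaction.**
- Days of contact between the α‑silyloxy aldehyde and an amine base invite C8 epimerisation.
- They also invite O8→O7 silyl migration.

The fallback sets out from 10. Methyl propiolate is hydroaluminated (DIBAL‑H, NMO, THF, 0 °C) to the vinylalane F6. This preformed α‑acrylate anion equivalent adds to 10 within hours under non‑basic conditions, and the sequence comes back at 12.

## Further compounds
F1 | step 16 | methyl (4R,6R)-3-acetoxy-6-methyl-2-methylidene-4,6-bis(triethylsilyloxy)oct-7-enoate | C=C[C@](C)(O[Si](CC)(CC)CC)C[C@@H](O[Si](CC)(CC)CC)C(OC(C)=O)C(=C)C(=O)OC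
F2 | step 16 | methyl (2E,4R,6R)-6-methyl-2-[(4,4,5,5-tetramethyl-1,3,2-dioxaborolan-2-yl)methyl]-4,6-bis(triethylsilyloxy)octa-2,7-dienoate | C=C[C@](C)(O[Si](CC)(CC)CC)C[C@@H](O[Si](CC)(CC)CC)/C=C(\CB1OC(C)(C)C(C)(C)O1)C(=O)OC
F3 | step 19 | seco-diene 3,10-diol 8-O-tiglate | C=C1C(=O)O[C@@H](/C=C(/C)[C@H](O)C=C)[C@H]1[C@H](OC(=O)/C(C)=C/C)C[C@@](C)(O)C=C
F4 | step 19 | 3,10-O-diisopropylsilylene seco-diene (eleven-membered silaketal) | C=C1C(=O)O[C@H]2/C=C(/C)[C@@H](C=C)O[Si](C(C)C)(C(C)C)O[C@@](C)(C=C)C[C@@H](OC(=O)/C(C)=C/C)[C@@H]12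
F5 | step 19 | 3,10-O-diisopropylsilylene derivative of 33 | C=C1C(=O)O[C@H]2/C=C(/C)[C@H]3/C=C\[C@](C)(O[Si](C(C)C)(C(C)C)O3)C[C@@H](OC(=O)/C(C)=C/C)[C@@H]12
F6 | step 7 | methyl 2-(diisobutylalumanyl)acrylate | C=C(C(=O)OC)[Al](CC(C)C)CC(C)C
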